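**Remark.** The target SMILES is read as the all‑S isomer, in which both flavanone units are 2,3‑cis. Unit 1 (unprimed locants, rings A and C) carries the 4‑methoxyphenyl group; unit 2 (doubly primed locants, rings A'' and C'') carries the 4‑hydroxyphenyl group.

## Retrosynthetic overview

1. Sikokianin A comes from its penta‑O‑benzyl ether by global hydrogenolysis; the aryl methyl ether is carried from the start.
2. Ring C'' is disconnected at C‑3''–C‑2'' and C‑4''–C‑4a'': a dearomatizing [4+2] annulation of a 2‑silyloxyfuran with an aryloxycarbenium ion (cationic 2‑oxadiene C‑4a''=C‑8a''–O‑1''=C‑2'').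
3. Enabling feature: the 1,4‑diketone C‑4(=O)–C‑3–C‑3''–C‑4''(=O) joining pyranone rings C and C'' is a ring‑opened furan. Its atoms O, C‑4, C‑3, C‑3'', C‑4'' are pre‑assembled as a 2‑silyloxyfuran fused to ring C, and the O‑1''–C‑2'' benzylic aryl ether with ring A'' is the four‑atom partner.
4. Stereocontrol: C‑2 by catalytic asymmetric conjugate arylation of a chromone; C‑2 then directs C‑3'' (anti face), the endo mode sets C‑2'', and kinetic protonation of the released unit‑1 enolate sets C‑3.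
5. Ring order: rings A and C arrive with the chromone; the furan ring is built on ring C (cyclopropanation, ring opening, enol lactonization, silylation); ring C'' closes in the key step as the furan ring opens; ring A'' comes from 3,5‑bis(benzyloxy)phenol.

Key step: step 9

## Route

Step 1
Reactants: 1 5,7-dihydroxy-4H-chromen-4-one
Product: 2 5,7-bis(benzyloxy)-4H-chromen-4-one
Conditions: BnBr, K2CO3, Bu4NI (cat.), DMF, 70 °C
Reagents that add atoms: benzyl bromide, BrCc1ccccc1
Why: Williamson etherification of both phenols (the chelated 5‑OH needs DMF and heat), the chromone ring being inert to carbonate.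

Step 2
Reactants: 2 5,7-bis(benzyloxy)-4H-chromen-4-one; 3 (4-methoxyphenyl)boronic acid
Product: 4 (2S)-5,7-bis(benzyloxy)-2-(4-methoxyphenyl)-2,3-dihydro-4H-chromen-4-one
Conditions: Pd(OCOCF3)2 (5 mol %), t‑BuPyOx (6 mol %; the enantiomer that delivers 2S, expected to be the R ligand), NH4PF6, H2O, ClCH2CH2Cl, 60 °C
Reagents that add atoms: none
Why: Palladium‑catalysed asymmetric conjugate addition of an arylboronic acid to a chromone, in which the chiral pyridine‑oxazoline aryl‑palladium species selects the enone face and so sets C‑2 as S.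

Step 3
Reactants: 4 (2S)-5,7-bis(benzyloxy)-2-(4-methoxyphenyl)-2,3-dihydro-4H-chromen-4-one
Product: 5 tert-butyl{[(2S)-5,7-bis(benzyloxy)-2-(4-methoxyphenyl)-2H-chromen-4-yl]oxy}dimethylsilane
Conditions: TBSOTf, Et3N, CH2Cl2, 0 °C
Reagents that add atoms: tert-butyldimethylsilyl trifluoromethanesulfonate, CC(C)(C)[Si](C)(C)OS(=O)(=O)C(F)(F)F
Why: Soft enolization (silyl triflate plus amine) gives the silyl enol ether without a free enolate, so retro‑oxa‑Michael ring opening and loss of the C‑2 configuration are avoided.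

Step 4
Reactants: 5 tert-butyl{[(2S)-5,7-bis(benzyloxy)-2-(4-methoxyphenyl)-2H-chromen-4-yl]oxy}dimethylsilane; 6 tert-butyl diazoacetate
Product: 7 tert-butyl (2S)-5,7-bis(benzyloxy)-7b-{[tert-butyl(dimethyl)silyl]oxy}-2-(4-methoxyphenyl)-1,1a,2,7b-tetrahydrocyclopropa[c]chromene-1-carboxylate (mixture of cyclopropane diastereomers)
Conditions: Rh2(OAc)4 (1 mol %), slow addition of 6, CH2Cl2, rt
Reagents that add atoms: none
Why: Rhodium‑carbenoid cyclopropanation of an electron‑rich silyl enol ether (donor–acceptor siloxycyclopropane synthesis); the new cyclopropane centres are erased in the next step and need no control.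

Step 5
Reactants: 7 tert-butyl (2S)-5,7-bis(benzyloxy)-7b-{[tert-butyl(dimethyl)silyl]oxy}-2-(4-methoxyphenyl)-1,1a,2,7b-tetrahydrocyclopropa[c]chromene-1-carboxylate
Product: 9 (4R)-7,9-bis(benzyloxy)-4-(4-methoxyphenyl)-3,4-dihydro-2H-furo[3,2-c]chromen-2-one, via flavanone-3-acetic acid 8 (not isolated)
Conditions: TFA/CH2Cl2 (1:4), 0 °C to rt; concentrate; then (CF3CO)2O, 2,6‑lutidine, CH2Cl2, 0 °C
Reagents that add atoms: none
Why: Acid opens the donor–acceptor cyclopropane between the siloxy carbon and the ester‑bearing carbon and cleaves the tert‑butyl ester to the γ‑keto acid; mixed‑anhydride activation under buffered conditions then gives the enol lactone (5‑exo attack of the ketone oxygen, loss of H‑3), with C‑3 becoming sp2 and the old C‑2 centre untouched (its descriptor becomes R by CIP only).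

Step 6
Reactants: 9 (4R)-7,9-bis(benzyloxy)-4-(4-methoxyphenyl)-3,4-dihydro-2H-furo[3,2-c]chromen-2-one
Product: 10 {[(4R)-7,9-bis(benzyloxy)-4-(4-methoxyphenyl)-4H-furo[3,2-c]chromen-2-yl]oxy}tri(propan-2-yl)silane
Conditions: TIPSOTf, Et3N, CH2Cl2, 0 °C; filtration through basic alumina under argon, used at once
Reagents that add atoms: triisopropylsilyl trifluoromethanesulfonate, CC(C)[Si](C(C)C)(C(C)C)OS(=O)(=O)C(F)(F)F
Why: O‑silylation and deprotonation of the enol lactone aromatize it to the 2‑silyloxyfuran (standard silyloxyfuran formation), leaving the single stereocentre untouched.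

Step 7
Reactants: 11 4-(benzyloxy)benzaldehyde
Product: 13 1-{[4-(benzyloxy)phenyl](chloro)methyl}-1H-benzotriazole (racemic), via benzotriazole–aldehyde hemiaminal 12 (not isolated)
Conditions: 1H‑benzotriazole, SOCl2, toluene, rt to 40 °C
Reagents that add atoms: 1H-benzotriazole, c1ccc2[nH]nnc2c1; thionyl chloride, O=S(Cl)Cl
Why: Katritzky benzotriazole chemistry, in which the aldehyde–benzotriazole adduct is converted by thionyl chloride into the 1‑(α‑chloroalkyl)benzotriazole.

Step 8
Reactants: 13 1-{[4-(benzyloxy)phenyl](chloro)methyl}-1H-benzotriazole; 14 3,5-bis(benzyloxy)phenol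
Product: 15 1-{[3,5-bis(benzyloxy)phenoxy][4-(benzyloxy)phenyl]methyl}-1H-benzotriazole (racemic)
Conditions: NaH, THF/DMF, 0 °C to rt
Reagents that add atoms: none
Why: Displacement of the activated chloride by the phenoxide oxygen (polar aprotic medium favours O‑ over C‑alkylation) is the standard route to 1‑(α‑aryloxyalkyl)benzotriazoles; the stereocentre is lost on later ionization.

Step 9
Reactants: 10 {[(4R)-7,9-bis(benzyloxy)-4-(4-methoxyphenyl)-4H-furo[3,2-c]chromen-2-yl]oxy}tri(propan-2-yl)silane; 15 1-{[3,5-bis(benzyloxy)phenoxy][4-(benzyloxy)phenyl]methyl}-1H-benzotriazole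
Product: 18 (2S,3S)-5,7-bis(benzyloxy)-3-{(2S,3S)-5,7-bis(benzyloxy)-2-[4-(benzyloxy)phenyl]-4-oxo-3,4-dihydro-2H-chromen-3-yl}-2-(4-methoxyphenyl)-2,3-dihydro-4H-chromen-4-one, via endo cycloadduct silyl ketal 16 (not isolated), via ring-opened triisopropylsilyl enol ether 17 (not isolated)
Conditions: TMSOTf (0.3 equiv), 4 Å MS, CH2Cl2, −78 to −30 °C; then Bu4NF/AcOH (1:1.5), THF, −78 to −40 °C
Reagents that add atoms: none
Why: Proposed new method: TMSOTf ionizes 15 to the E‑configured aryloxycarbenium ion (cationic 2‑oxadiene C‑4a''=C‑8a''–O‑1''=C‑2''), whose C‑2'' is attacked by C‑3'' of the silyloxyfuran (its 2,3‑bond acting as a cyclic silyl ketene acetal), and the resulting O‑silyl lactonium carbon C‑4'' is captured by the ortho carbon C‑4a'' of the tethered phloroglucinol ring in a 6‑exo‑trig Friedel–Crafts closure; this is a dearomatizing formal [4+2] annulation whose closest known relatives are the oxa‑Povarov reaction of aryloxycarbenium ions with alkenes and the benzotriazole‑mediated Mukaiyama‑type alkylation of silyl ketene acetals. The silyl ketal 16 then fragments at its C‑4''–O(enol) bond with silyl transfer, giving the aryl ketone of ring C'' and the silyl enol ether 17, while benzotriazole takes up the proton released on rearomatization so that the silyl triflate turns over. C‑3'' is set by approach of the oxadiene to the furan face anti to the 4‑methoxyphenyl group on the adjacent sp3 carbon C‑2, and C‑2'' by the endo orientation (aryloxy ring stacked over the furochromene, bulky OSi(iPr)3 on the exo side), which places the outside 4‑(benzyloxy)phenyl group cis to C‑3 on the new ring. C‑3 is set last by kinetic protonation of the enolate freed from 17 by Bu4NF/AcOH, on the face anti to the pseudoaxial 2‑aryl group (A(1,2) strain), giving the 2,3‑cis unit 1. The step needs α‑ over γ‑regioselectivity on the furan, endo and anti‑facial selectivity, and C–C bond formation faster than hydride transfer from H‑2; the fully substituted γ‑carbon C‑4 shielded by the peri 5‑benzyloxy group, the bulky silyl group and the high nucleophilicity of the ketene acetal carbon at −78 °C should secure these.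

Step 10
Reactants: 18 (2S,3S)-5,7-bis(benzyloxy)-3-{(2S,3S)-5,7-bis(benzyloxy)-2-[4-(benzyloxy)phenyl]-4-oxo-3,4-dihydro-2H-chromen-3-yl}-2-(4-methoxyphenyl)-2,3-dihydro-4H-chromen-4-one
Product: 19 sikokianin A, (2S,3S)-3-[(2S,3S)-5,7-dihydroxy-2-(4-hydroxyphenyl)-4-oxo-3,4-dihydro-2H-chromen-3-yl]-5,7-dihydroxy-2-(4-methoxyphenyl)-2,3-dihydro-4H-chromen-4-one
Conditions: H2 (1 atm), Pd/C (10 wt % palladium on carbon), EtOAc/MeOH, rt
Reagents that add atoms: none
Why: Hydrogenolysis of the five aryl benzyl ethers under neutral conditions, so the epimerizable cis centres C‑3 and C‑3'' are not enolized and the cyclic benzylic C‑2–O bonds, which cleave far more slowly, survive.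

## Compound list

1 | 5,7-dihydroxy-4H-chromen-4-one | O=c1ccoc2cc(O)cc(O)c12 | starting material
2 | 5,7-bis(benzyloxy)-4H-chromen-4-one | O=c1ccoc2cc(OCc3ccccc3)cc(OCc3ccccc3)c12 | intermediate
3 | (4-methoxyphenyl)boronic acid | COc1ccc(B(O)O)cc1 | starting material
4 | (2S)-5,7-bis(benzyloxy)-2-(4-methoxyphenyl)-2,3-dihydro-4H-chromen-4-one | COc1ccc([C@H]2Oc3cc(OCc4ccccc4)cc(OCc4ccccc4)c3C(=O)C2)cc1 | intermediate
5 | tert-butyl{[(2S)-5,7-bis(benzyloxy)-2-(4-methoxyphenyl)-2H-chromen-4-yl]oxy}dimethylsilane | COc1ccc([C@H]2Oc3cc(OCc4ccccc4)cc(OCc4ccccc4)c3C(O[Si](C)(C)C(C)(C)C)=C2)cc1 | intermediate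
6 | tert-butyl diazoacetate | CC(C)(C)OC(=O)C=[N+]=[N-] | starting material
7 | tert-butyl (2S)-5,7-bis(benzyloxy)-7b-{[tert-butyl(dimethyl)silyl]oxy}-2-(4-methoxyphenyl)-1,1a,2,7b-tetrahydrocyclopropa[c]chromene-1-carboxylate (cyclopropane centres undefined, mixture) | COc1ccc([C@H]2Oc3cc(OCc4ccccc4)cc(OCc4ccccc4)c3C3(O[Si](C)(C)C(C)(C)C)C(C(=O)OC(C)(C)C)C23)cc1 | intermediate
8 | 2-[(2S)-5,7-bis(benzyloxy)-2-(4-methoxyphenyl)-4-oxo-3,4-dihydro-2H-chromen-3-yl]acetic acid (C‑3 epimers) | COc1ccc([C@H]2Oc3cc(OCc4ccccc4)cc(OCc4ccccc4)c3C(=O)C2CC(=O)O)cc1 | intermediate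
9 | (4R)-7,9-bis(benzyloxy)-4-(4-methoxyphenyl)-3,4-dihydro-2H-furo[3,2-c]chromen-2-one | COc1ccc([C@H]2Oc3cc(OCc4ccccc4)cc(OCc4ccccc4)c3C3=C2CC(=O)O3)cc1 | intermediate
10 | {[(4R)-7,9-bis(benzyloxy)-4-(4-methoxyphenyl)-4H-furo[3,2-c]chromen-2-yl]oxy}tri(propan-2-yl)silane | COc1ccc([C@H]2Oc3cc(OCc4ccccc4)cc(OCc4ccccc4)c3-c3oc(O[Si](C(C)C)(C(C)C)C(C)C)cc32)cc1 | intermediate
11 | 4-(benzyloxy)benzaldehyde | O=Cc1ccc(OCc2ccccc2)cc1 | starting material
12 | (1H-benzotriazol-1-yl)[4-(benzyloxy)phenyl]methanol (racemic) | OC(c1ccc(OCc2ccccc2)cc1)n1nnc2ccccc21 | intermediate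
13 | 1-{[4-(benzyloxy)phenyl](chloro)methyl}-1H-benzotriazole (racemic) | ClC(c1ccc(OCc2ccccc2)cc1)n1nnc2ccccc21 | intermediate
14 | 3,5-bis(benzyloxy)phenol | Oc1cc(OCc2ccccc2)cc(OCc2ccccc2)c1 | starting material
15 | 1-{[3,5-bis(benzyloxy)phenoxy][4-(benzyloxy)phenyl]methyl}-1H-benzotriazole (racemic) | C(Oc1cc(OCc2ccccc2)cc(OCc2ccccc2)c1)(c1ccc(OCc2ccccc2)cc1)n1nnc2ccccc21 | intermediate
16 | endo [4+2] cycloadduct: the 2,3-dihydrofuran ring (O, C‑4, C‑3, C‑3'', C‑4'') still joins both units; C‑4'' carries OSi(iPr)3, the ring oxygen and the new bond to C‑4a''; ring C'' is fused on the face anti to the 4‑methoxyphenyl group; H‑3'' and H‑2'' cis (unit‑1 C‑2 R, C‑3'' S, C‑2'' S, C‑4'' R) | COc1ccc([C@H]2Oc3cc(OCc4ccccc4)cc(OCc4ccccc4)c3C3=C2[C@H]2[C@@H](c4ccc(OCc5ccccc5)cc4)Oc4cc(OCc5ccccc5)cc(OCc5ccccc5)c4[C@@]2(O[Si](C(C)C)(C(C)C)C(C)C)O3)cc1 | intermediate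
17 | (2S,3S)-5,7-bis(benzyloxy)-2-[4-(benzyloxy)phenyl]-3-[(2R)-5,7-bis(benzyloxy)-2-(4-methoxyphenyl)-4-{[tri(propan-2-yl)silyl]oxy}-2H-chromen-3-yl]-2,3-dihydro-4H-chromen-4-one | COc1ccc([C@H]2Oc3cc(OCc4ccccc4)cc(OCc4ccccc4)c3C(O[Si](C(C)C)(C(C)C)C(C)C)=C2[C@@H]2C(=O)c3c(OCc4ccccc4)cc(OCc4ccccc4)cc3O[C@@H]2c2ccc(OCc3ccccc3)cc2)cc1 | intermediate
18 | (2S,3S)-5,7-bis(benzyloxy)-3-{(2S,3S)-5,7-bis(benzyloxy)-2-[4-(benzyloxy)phenyl]-4-oxo-3,4-dihydro-2H-chromen-3-yl}-2-(4-methoxyphenyl)-2,3-dihydro-4H-chromen-4-one | COc1ccc([C@H]2Oc3cc(OCc4ccccc4)cc(OCc4ccccc4)c3C(=O)[C@H]2[C@@H]2C(=O)c3c(OCc4ccccc4)cc(OCc4ccccc4)cc3O[C@@H]2c2ccc(OCc3ccccc3)cc2)cc1 | intermediate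
19 | sikokianin A, (2S,3S)-3-[(2S,3S)-5,7-dihydroxy-2-(4-hydroxyphenyl)-4-oxo-3,4-dihydro-2H-chromen-3-yl]-5,7-dihydroxy-2-(4-methoxyphenyl)-2,3-dihydro-4H-chromen-4-one | COc1ccc([C@H]2Oc3cc(O)cc(O)c3C(=O)[C@H]2[C@@H]2C(=O)c3c(O)cc(O)cc3O[C@@H]2c2ccc(O)cc2)cc1 | target

## Step count and risks

Total step count: 10. Longest linear sequence: 8 steps (steps 1–6, 9 and 10); steps 7 and 8 make the second fragment.

Steps most likely to fail:

**Step 9.** The O‑silyl lactonium ion may lose its silyl group or H‑3'' faster than the tethered ring attacks it, the oxadiene may approach with poor endo or facial selectivity, or protonation at C‑3 may be unselective. The fallback separates the two bond formations and sets out from 10 and 15. ZnBr2‑mediated benzotriazole α‑aryloxyalkylation of the silyloxyfuran (a known Mukaiyama‑type C‑alkylation) is stopped after aqueous work‑up at the C‑3 alkylated enol lactone (3S,4R)-3-{(S)-[3,5-bis(benzyloxy)phenoxy][4-(benzyloxy)phenyl]methyl}-7,9-bis(benzyloxy)-4-(4-methoxyphenyl)-3,4-dihydro-2H-furo[3,2-c]chromen-2-one F1, which is separated from its benzylic epimer. Ring C'' is then closed in a separate acid‑promoted intramolecular Friedel–Crafts acylation in which the enol lactone is the acyl donor (BF3·OEt2 or Sc(OTf)3, CH2Cl2, −20 °C). The liberated unit‑1 enol is protonated on buffered work‑up, and the sequence returns to the route at 18.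

**Step 4.** The rhodium carbenoid may insert into the benzylic ether C–H bonds or add to the electron‑rich arenes instead of the hindered trisubstituted enol ether. The fallback sets out from 5 and replaces carbenoid chemistry by radical α‑alkylation. Visible‑light photoredox reaction with tert‑butyl bromoacetate (Ru(bpy)3Cl2, 2,6‑lutidine, DMF, blue light; known for silyl enol ethers and α‑bromo esters) gives tert-butyl 2-[(2S)-5,7-bis(benzyloxy)-2-(4-methoxyphenyl)-4-oxo-3,4-dihydro-2H-chromen-3-yl]acetate F2. TFA then cleaves the ester, and the sequence returns to the route at 8 inside step 5.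

**Step 2.** The peri‑benzyloxy chromone may react slowly, with protodeboronation of the electron‑rich boronic acid and eroded enantioselectivity. The fallback sets out from 2 and uses resolution instead of asymmetric C–C bond formation. Non‑asymmetric conjugate arylation with 3 (Pd(OCOCF3)2, 2,2'‑bipyridine) gives racemic 5,7-bis(benzyloxy)-2-(4-methoxyphenyl)-2,3-dihydro-4H-chromen-4-one F3. Kinetic resolution by asymmetric transfer hydrogenation (RuCl(p‑cymene)(TsDPEN) of the configuration that reduces the 2R ketone, HCO2H/Et3N) converts the unwanted enantiomer into (2R,4R)-5,7-bis(benzyloxy)-2-(4-methoxyphenyl)-3,4-dihydro-2H-chromen-4-ol F4. The unreacted 2S ketone is separated by chromatography, and the sequence returns to the route at 4.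

## Further compounds

F1 | step 9 | (3S,4R)-3-{(S)-[3,5-bis(benzyloxy)phenoxy][4-(benzyloxy)phenyl]methyl}-7,9-bis(benzyloxy)-4-(4-methoxyphenyl)-3,4-dihydro-2H-furo[3,2-c]chromen-2-one | COc1ccc([C@H]2Oc3cc(OCc4ccccc4)cc(OCc4ccccc4)c3C3=C2[C@@H]([C@@H](c2ccc(OCc4ccccc4)cc2)Oc2cc(OCc4ccccc4)cc(OCc4ccccc4)c2)C(=O)O3)cc1
F2 | step 4 | tert-butyl 2-[(2S)-5,7-bis(benzyloxy)-2-(4-methoxyphenyl)-4-oxo-3,4-dihydro-2H-chromen-3-yl]acetate (C‑3 epimers) | COc1ccc([C@H]2Oc3cc(OCc4ccccc4)cc(OCc4ccccc4)c3C(=O)C2CC(=O)OC(C)(C)C)cc1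
F3 | step 2 | racemic 5,7-bis(benzyloxy)-2-(4-methoxyphenyl)-2,3-dihydro-4H-chromen-4-one | COc1ccc(C2Oc3cc(OCc4ccccc4)cc(OCc4ccccc4)c3C(=O)C2)cc1
F4 | step 2 | (2R,4R)-5,7-bis(benzyloxy)-2-(4-methoxyphenyl)-3,4-dihydro-2H-chromen-4-ol | COc1ccc([C@@H]2Oc3cc(OCc4ccccc4)cc(OCc4ccccc4)c3[C@H](O)C2)cc1
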